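**Retrosynthetic overview**
- Larreantin comes from its bis-O-benzyl ether by hydrogenolysis; the quinone is restored by air.
- Only the benzenoid ring is built: a Diels–Alder reaction of 2-methoxy-1,4-benzoquinone (quinone ring bought intact) with an (E)-1-aryl-2-methyl-3-benzylbuta-1,3-diene, then DDQ aromatisation.
- The diene comes from a Suzuki coupling (central C2–C3 bond) of a (Z)-alkenyl boronate with a 2-bromoallyl arene.
- Both halves come from one aryl bromide: Sonogashira coupling with propyne then Cu-catalysed borylation, and Grignard allylation with 2,3-dibromopropene.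

Assumption: the target has no stereocentre and no configurationally stable axis, so it is achiral and "single enantiomer" is read as the single structure drawn; compounds 1, 2, 5, 7 and 10 are taken as commercial.

**Route**

Step 1
Reactants: 1 1-(benzyloxy)-4-bromo-2-methoxybenzene; 2 2,3-dibromoprop-1-ene
Product: 4 1-(benzyloxy)-4-(2-bromoprop-2-en-1-yl)-2-methoxybenzene, via aryl Grignard reagent 3 (not isolated)
Conditions: Mg, I2 (cat.), THF, reflux; then 2 (1.2 equiv), CuI (5 mol %), THF, 0 °C → rt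
Reagents that add atoms: 2,3-dibromoprop-1-ene (2), C=C(Br)CBr; magnesium, [Mg] (kept only in intermediate 3)
Why: Grignard formation followed by copper-catalysed allylic substitution on 2,3-dibromopropene (SN2 and SN2′ give the same product, the vinylic C–Br bond is inert); no stereocentre is formed.

Step 2
Reactants: 1 1-(benzyloxy)-4-bromo-2-methoxybenzene; 5 propyne
Product: 6 1-(benzyloxy)-2-methoxy-4-(prop-1-yn-1-yl)benzene
Conditions: 5 (3 equiv), PdCl2(PPh3)2 (3 mol %), CuI (5 mol %), Et3N–THF, sealed tube, 70 °C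
Reagents that add atoms: propyne (5), CC#C
Why: Sonogashira coupling of the aryl bromide with the terminal alkyne, the sealed tube holding the volatile propyne in solution; no stereocentre is formed.

Step 3
Reactants: 6 1-(benzyloxy)-2-methoxy-4-(prop-1-yn-1-yl)benzene; 7 bis(pinacolato)diboron
Product: 8 2-[(1Z)-1-[4-(benzyloxy)-3-methoxyphenyl]prop-1-en-2-yl]-4,4,5,5-tetramethyl-1,3,2-dioxaborolane
Conditions: 7 (1.1 equiv), CuCl (5 mol %), P(p-tol)3 (6 mol %), NaOt-Bu (10 mol %), MeOH (2 equiv), THF, rt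
Reagents that add atoms: bis(pinacolato)diboron (7), CC1(C)OB(OC1(C)C)B1OC(C)(C)C(C)(C)O1
Why: Copper-catalysed formal hydroboration (syn borylcupration, then protodemetalation with retention) puts copper at the benzylic carbon and boron on the methyl-bearing carbon, which fixes the Z geometry (aryl cis to methyl, trans to boron).

Step 4
Reactants: 8 2-[(1Z)-1-[4-(benzyloxy)-3-methoxyphenyl]prop-1-en-2-yl]-4,4,5,5-tetramethyl-1,3,2-dioxaborolane; 4 1-(benzyloxy)-4-(2-bromoprop-2-en-1-yl)-2-methoxybenzene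
Product: 9 (1E)-1,4-bis[4-(benzyloxy)-3-methoxyphenyl]-2-methyl-3-methylidenebut-1-ene
Conditions: Pd(dppf)Cl2 (5 mol %), K3PO4 (3 equiv), dioxane–H2O (5:1), 80 °C
Reagents that add atoms: none
Why: Suzuki–Miyaura coupling of two alkenyl partners goes with retention at both sp2 carbons, so the aryl group stays trans to the new C–C bond and the (E)-1-aryl diene needed for the cycloaddition results.

Step 5
Reactants: 9 (1E)-1,4-bis[4-(benzyloxy)-3-methoxyphenyl]-2-methyl-3-methylidenebut-1-ene; 10 2-methoxy-1,4-benzoquinone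
Product: 12 8-[4-(benzyloxy)-3-methoxyphenyl]-6-[4-(benzyloxy)-3-methoxybenzyl]-2-methoxy-7-methylnaphthalene-1,4-dione, via endo cycloadduct 11 (not isolated)
Conditions: 10 (1.5 equiv), toluene, 100 °C, sealed tube; then DDQ (2.2 equiv), rt
Reagents that add atoms: 2-methoxy-1,4-benzoquinone (10), COC1=CC(=O)C=CC1=O
Why: Thermal Diels–Alder reaction at the unsubstituted quinone double bond is steered by the C-1 carbonyl (C-4 is deactivated as a vinylogous ester), so the aryl-bearing diene terminus bonds next to C-1, and DDQ dehydrogenation (aromatisation) then removes the three transient stereocentres of the adduct.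

Step 6
Reactants: 12 8-[4-(benzyloxy)-3-methoxyphenyl]-6-[4-(benzyloxy)-3-methoxybenzyl]-2-methoxy-7-methylnaphthalene-1,4-dione
Product: 14 larreantin, via naphthohydroquinone 13 (not isolated)
Conditions: H2 (1 atm), 10% Pd/C, EtOAc–MeOH, rt; filter, then stir under air, rt
Reagents that add atoms: none
Why: Catalytic hydrogenolysis cleaves both aryl benzyl ethers while reducing the quinone to the hydroquinone, which autoxidises back to the quinone in air; no stereocentre is involved.

**Compound list**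
1 | 1-(benzyloxy)-4-bromo-2-methoxybenzene | COc1cc(Br)ccc1OCc1ccccc1 | starting material
2 | 2,3-dibromoprop-1-ene | C=C(Br)CBr | starting material
3 | [4-(benzyloxy)-3-methoxyphenyl]magnesium bromide | COc1cc([Mg]Br)ccc1OCc1ccccc1 | intermediate
4 | 1-(benzyloxy)-4-(2-bromoprop-2-en-1-yl)-2-methoxybenzene | C=C(Br)Cc1ccc(OCc2ccccc2)c(OC)c1 | intermediate
5 | propyne | CC#C | starting material
6 | 1-(benzyloxy)-2-methoxy-4-(prop-1-yn-1-yl)benzene | CC#Cc1ccc(OCc2ccccc2)c(OC)c1 | intermediate
7 | bis(pinacolato)diboron | CC1(C)OB(OC1(C)C)B1OC(C)(C)C(C)(C)O1 | starting material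
8 | 2-[(1Z)-1-[4-(benzyloxy)-3-methoxyphenyl]prop-1-en-2-yl]-4,4,5,5-tetramethyl-1,3,2-dioxaborolane (aryl cis to methyl, trans to boron) | C/C(=C\c1ccc(OCc2ccccc2)c(OC)c1)B1OC(C)(C)C(C)(C)O1 | intermediate
9 | (1E)-1,4-bis[4-(benzyloxy)-3-methoxyphenyl]-2-methyl-3-methylidenebut-1-ene | C=C(Cc1ccc(OCc2ccccc2)c(OC)c1)/C(C)=C/c1ccc(OCc2ccccc2)c(OC)c1 | intermediate
10 | 2-methoxy-1,4-benzoquinone | COC1=CC(=O)C=CC1=O | starting material
11 | racemic cis-fused endo cycloadduct, 8-[4-(benzyloxy)-3-methoxyphenyl]-6-[4-(benzyloxy)-3-methoxybenzyl]-2-methoxy-7-methyl-4a,5,8,8a-tetrahydronaphthalene-1,4-dione, H-4a, H-8a and H-8 all cis (one enantiomer drawn) | COC1=CC(=O)[C@H]2CC(Cc3ccc(OCc4ccccc4)c(OC)c3)=C(C)[C@@H](c3ccc(OCc4ccccc4)c(OC)c3)[C@H]2C1=O | intermediate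
12 | 8-[4-(benzyloxy)-3-methoxyphenyl]-6-[4-(benzyloxy)-3-methoxybenzyl]-2-methoxy-7-methylnaphthalene-1,4-dione | COC1=CC(=O)c2cc(Cc3ccc(OCc4ccccc4)c(OC)c3)c(C)c(-c3ccc(OCc4ccccc4)c(OC)c3)c2C1=O | intermediate
13 | 8-(4-hydroxy-3-methoxyphenyl)-6-(4-hydroxy-3-methoxybenzyl)-2-methoxy-7-methylnaphthalene-1,4-diol | COc1cc(O)c2cc(Cc3ccc(O)c(OC)c3)c(C)c(-c3ccc(O)c(OC)c3)c2c1O | intermediate
14 | larreantin, 8-(4-hydroxy-3-methoxyphenyl)-6-(4-hydroxy-3-methoxybenzyl)-2-methoxy-7-methylnaphthalene-1,4-dione (achiral) | COC1=CC(=O)c2cc(Cc3ccc(O)c(OC)c3)c(C)c(-c3ccc(O)c(OC)c3)c2C1=O | target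

**Totals**
Total step count: 6.
Longest linear sequence: 5 steps (steps 2, 3, 4, 5, 6; 1 → 6 → 8 → 9 → 12 → 14); step 1 is the side branch.

**Three steps most likely to fail, with fallbacks**

Step 5 (Diels–Alder and aromatisation). The thermal regioselectivity with a methoxyquinone may be only moderate, giving some 5-aryl isomer, and DDQ can attack the electron-rich diarylmethane CH2. The fallback sets out from diene 9 and comes back at 12. Dakin oxidation of commercial 5-bromovanillin (H2O2, NaOH, THF–H2O) gives 2-bromo-6-methoxybenzene-1,4-diol F4. Oxidation with NaIO4 (CH2Cl2–H2O) gives 2-bromo-6-methoxy-1,4-benzoquinone F5. Cycloaddition of 9 with F5 (toluene, 60–80 °C) takes place at the bromo-bearing double bond with the aryl terminus bonding to the C–Br carbon, giving the bromo cycloadduct F6. Et3N removes HBr to give the 5,8-dihydronaphthoquinone F7, which tautomerises to the bis-O-benzyl naphthalene-1,4-diol F8. Air or Ag2O then oxidises F8 to 12. Here the halogen enforces the regiochemistry and only a mild two-electron oxidation is needed.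

Step 4 (Suzuki coupling). The α-methyl alkenyl boronate is hindered and may transmetalate slowly or protodeboronate, and base may eliminate HBr from 4. The fallback sets out from aryl bromide 1 and comes back at diene 9, bypassing 4, 6 and 8. Heck reaction of 1 with 3-methylbut-3-en-2-one (Pd(OAc)2, P(o-tol)3, Et3N, DMF, 100 °C) gives (E)-4-[4-(benzyloxy)-3-methoxyphenyl]-3-methylbut-3-en-2-one F1. Kinetic enolisation at the methyl ketone (KHMDS, THF, −78 °C) and trapping with PhNTf2 gives (3E)-4-[4-(benzyloxy)-3-methoxyphenyl]-3-methylbuta-1,3-dien-2-yl trifluoromethanesulfonate F2. Negishi coupling of F2 (Pd(PPh3)4, THF, 50 °C) with [4-(benzyloxy)-3-methoxybenzyl]zinc chloride F3, made in the flask from 4-(benzyloxy)-3-methoxybenzyl chloride, Zn dust and LiCl, gives 9. This forms the sp2–sp3 C3–CH2Ar bond instead of the hindered sp2–sp2 bond.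

Step 6 (debenzylation). Hydrogenation may over-reduce the quinone or the re-oxidation may be incomplete. The fallback sets out from 12 and comes back at 14 with no new compound: a non-reductive Lewis-acid dealkylation with BCl3 and pentamethylbenzene as benzyl-cation scavenger (CH2Cl2, −78 °C), so the quinone never leaves its oxidation state. This is a change of mechanism rather than of disconnection.

**Further compounds**
F1 | step 4 | (E)-4-[4-(benzyloxy)-3-methoxyphenyl]-3-methylbut-3-en-2-one | CC(=O)/C(C)=C/c1ccc(OCc2ccccc2)c(OC)c1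
F2 | step 4 | (3E)-4-[4-(benzyloxy)-3-methoxyphenyl]-3-methylbuta-1,3-dien-2-yl trifluoromethanesulfonate | C=C(OS(=O)(=O)C(F)(F)F)/C(C)=C/c1ccc(OCc2ccccc2)c(OC)c1
F3 | step 4 | [4-(benzyloxy)-3-methoxybenzyl]zinc chloride | COc1cc(C[Zn]Cl)ccc1OCc1ccccc1
F4 | step 5 | 2-bromo-6-methoxybenzene-1,4-diol | COc1cc(O)cc(Br)c1O
F5 | step 5 | 2-bromo-6-methoxy-1,4-benzoquinone | COC1=CC(=O)C=C(Br)C1=O
F6 | step 5 | racemic cis-fused endo adduct, 8a-bromo-8-[4-(benzyloxy)-3-methoxyphenyl]-6-[4-(benzyloxy)-3-methoxybenzyl]-2-methoxy-7-methyl-4a,5,8,8a-tetrahydronaphthalene-1,4-dione, H-4a, Br-8a and H-8 cis (one enantiomer drawn) | COC1=CC(=O)[C@H]2CC(Cc3ccc(OCc4ccccc4)c(OC)c3)=C(C)[C@@H](c3ccc(OCc4ccccc4)c(OC)c3)[C@@]2(Br)C1=O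
F7 | step 5 | racemic 8-[4-(benzyloxy)-3-methoxyphenyl]-6-[4-(benzyloxy)-3-methoxybenzyl]-2-methoxy-7-methyl-5,8-dihydronaphthalene-1,4-dione (one enantiomer drawn) | COC1=CC(=O)C2=C(C1=O)[C@H](c1ccc(OCc3ccccc3)c(OC)c1)C(C)=C(Cc1ccc(OCc3ccccc3)c(OC)c1)C2
F8 | step 5 | 8-[4-(benzyloxy)-3-methoxyphenyl]-6-[4-(benzyloxy)-3-methoxybenzyl]-2-methoxy-7-methylnaphthalene-1,4-diol | COc1cc(O)c2cc(Cc3ccc(OCc4ccccc4)c(OC)c3)c(C)c(-c3ccc(OCc4ccccc4)c(OC)c3)c2c1O
F0 | step 6 | none | none
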